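**Plan**

1. Retrosynthesis: the two phenols are unmasked last, from the C5 methyl ether and a C4' isopropyl ether. The C4 carbonyl is traced back to the C4 methylene of a 4H-chromene, and that to a flavylium cation.
2. The pyrylium ring is then cut at C3–C4 and O1–C2. The enabling feature: C2 with ring B and the C3 methoxy group make up an aryl methoxymethyl ketone, and C4 with ring A makes up a salicylaldehyde whose only free hydroxyl is the future O1.
3. Forward: ring A aldehyde 4 comes from 1,2,3,5-tetramethoxybenzene (formylation, cleavage of the crowded ortho methyl ether). Ring B ketone 9 comes from 4-bromo-3-methoxyphenol (isopropylation, aryllithium plus Weinreb amide).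
4. Acid condensation of 4 with 9 closes ring C, the only ring made, as flavylium salt 11. Hydride addition at C4, oxidation of the C4 methylene to the carbonyl and BCl3 dealkylation follow.
5. Stereochemistry: the target has no stereocentre. The enone geometry of the open-chain intermediate is the only stereochemical element on the way, and the acid equilibrates it.

Key step: step 5

Remark: amide 7 is treated as a purchasable Weinreb amide. The benzyl ether that could protect the C4' oxygen is replaced by an isopropyl ether, because a benzylic ether CH2 would compete in the peroxide oxidation of step 7.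

**Route**

Step 1
Reactants: 1 1,2,3,5-tetramethoxybenzene
Product: 3 2,3,4,6-tetramethoxybenzaldehyde, via aryl iminium salt 2 (not isolated)
Conditions: POCl3, DMF, 0 °C to 60 °C; then ice-water
Reagents that add atoms: N,N-dimethylformamide CN(C)C=O; water O
Why: Vilsmeier–Haack formylation: the two unsubstituted positions of 1 are equivalent and each is activated by two ortho and one para methoxy group, so a single aldehyde should result once iminium salt 2 is hydrolysed.

Step 2
Reactants: 3 2,3,4,6-tetramethoxybenzaldehyde
Product: 4 2-hydroxy-3,4,6-trimethoxybenzaldehyde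
Conditions: BCl3 (1.1 equiv), CH2Cl2, −78 °C to 0 °C; then H2O
Reagents that add atoms: none
Why: Chelation-directed Lewis-acid cleavage of an aryl methyl ether ortho to a carbonyl group: the C2 methoxy group is twisted out of the ring plane by its C3 neighbour, which makes its oxygen the more basic of the two ortho ethers, so one equivalent of BCl3 at low temperature should free this hydroxyl preferentially.

Step 3
Reactants: 5 4-bromo-3-methoxyphenol
Product: 6 1-bromo-4-isopropoxy-2-methoxybenzene
Conditions: 2-bromopropane, K2CO3, DMF, 60 °C
Reagents that add atoms: 2-bromopropane CC(C)Br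
Why: Williamson ether synthesis on the only phenol; the isopropyl ether should survive butyllithium, HCl, LiAlH4 and the peroxide oxidation, and it falls to BCl3 in the last step.

Step 4
Reactants: 6 1-bromo-4-isopropoxy-2-methoxybenzene; 7 N,2-dimethoxy-N-methylacetamide
Product: 9 1-(4-isopropoxy-2-methoxyphenyl)-2-methoxyethan-1-one, via aryllithium 8 (not isolated)
Conditions: n-BuLi, THF, −78 °C; then 7, −78 °C to 0 °C; then 1 M HCl
Reagents that add atoms: none
Why: Bromine–lithium exchange followed by Weinreb ketone synthesis: the bromine fixes the acylation site para to the isopropoxy group, and the N-methoxy-N-methyl amide should hold the adduct at the ketone oxidation level until the acidic quench.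

Step 5
Reactants: 4 2-hydroxy-3,4,6-trimethoxybenzaldehyde; 9 1-(4-isopropoxy-2-methoxyphenyl)-2-methoxyethan-1-one
Product: 11 4'-isopropoxy-3,5,7,8,2'-pentamethoxyflavylium chloride, via open-chain enone 10 (not isolated)
Conditions: dry HCl (g), EtOAc, 0 °C; then rt, 48 h
Reagents that add atoms: hydrogen chloride Cl
Why: HCl activates the formyl group of 4, the enol of 9 adds to it through the methoxy-bearing methylene, and loss of water gives enone 10 and with it the C3–C4 bond. Acid equilibrates the enone geometry, the ring A hydroxyl adds to the protonated aryl ketone in a 6-exo-trig closure, and loss of a second water molecule aromatises the new ring to the pyrylium, which sets the O1–C2 bond. The closest known reaction type is the acid-mediated condensation of salicylaldehydes with aryl methoxymethyl ketones to 3-methoxyflavylium salts. No stereocentre is formed. The step needs one ring-fusion regiochemistry and one direction of enolisation, and both are fixed by the substrates: 4 has a single free hydroxyl, next to the future C8 methoxy group, and 9 has a single enolisable carbon. The chloride salt should separate from ethyl acetate, which pulls the equilibria toward the cation.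

Step 6
Reactants: 11 4'-isopropoxy-3,5,7,8,2'-pentamethoxyflavylium chloride
Product: 12 2-(4-isopropoxy-2-methoxyphenyl)-3,5,7,8-tetramethoxy-4H-chromene
Conditions: LiAlH4, THF, 0 °C, argon; then H2O; used directly
Reagents that add atoms: none
Why: Hydride addition to a 2-aryl-1-benzopyrylium cation: LiAlH4 in an ether solvent is expected to deliver hydride to C4 and not to the aryl-bearing C2, which gives the 4H-chromene with its C2=C3 enol ether still conjugated to ring B.

Step 7
Reactants: 12 2-(4-isopropoxy-2-methoxyphenyl)-3,5,7,8-tetramethoxy-4H-chromene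
Product: 14 4'-isopropoxy-3,5,7,8,2'-pentamethoxyflavone, via C4 tert-butyl peroxide 13 (not isolated)
Conditions: Rh2(cap)4 (dirhodium tetrakis(caprolactamate), 1 mol %), t-BuOOH (5 equiv, in decane), K2CO3, CH2Cl2, rt; then Et3N
Reagents that add atoms: tert-butyl hydroperoxide CC(C)(C)OO
Why: Allylic and benzylic methylene oxidation with tert-butyl hydroperoxide under dirhodium caprolactamate catalysis: tert-butylperoxyl radicals should abstract hydrogen from C4, the doubly activated position between ring A and the C2=C3 enol ether, the radical is trapped as mixed peroxide 13, and base-assisted loss of tert-butanol (Kornblum–DeLaMare fragmentation) gives the γ-pyranone.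

Step 8
Reactants: 14 4'-isopropoxy-3,5,7,8,2'-pentamethoxyflavone
Product: 15 5,4'-dihydroxy-3,7,8,2'-tetramethoxyflavone
Conditions: BCl3 (4 equiv), CH2Cl2, −78 °C to 0 °C; then H2O
Reagents that add atoms: none
Why: Lewis-acid ether cleavage: BCl3 should dealkylate the secondary isopropyl ether quickly and the C5 methyl ether through a six-membered chelate with the C4 carbonyl, whereas the methyl ethers at C3, C7, C8 and C2' should remain at 0 °C.

**Compound list**

1 | 1,2,3,5-tetramethoxybenzene | COc1cc(OC)c(OC)c(OC)c1 | starting material
2 | dimethyl(2,3,4,6-tetramethoxybenzylidene)iminium dichlorophosphate | COc1cc(OC)c(OC)c(OC)c1C=[N+](C)C.[O-]P(=O)(Cl)Cl | intermediate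
3 | 2,3,4,6-tetramethoxybenzaldehyde | COc1cc(OC)c(OC)c(OC)c1C=O | intermediate
4 | 2-hydroxy-3,4,6-trimethoxybenzaldehyde | COc1cc(OC)c(OC)c(O)c1C=O | intermediate
5 | 4-bromo-3-methoxyphenol | COc1cc(O)ccc1Br | starting material
6 | 1-bromo-4-isopropoxy-2-methoxybenzene | COc1cc(OC(C)C)ccc1Br | intermediate
7 | N,2-dimethoxy-N-methylacetamide | COCC(=O)N(C)OC | starting material
8 | (4-isopropoxy-2-methoxyphenyl)lithium | [Li]c1ccc(OC(C)C)cc1OC | intermediate
9 | 1-(4-isopropoxy-2-methoxyphenyl)-2-methoxyethan-1-one | COCC(=O)c1ccc(OC(C)C)cc1OC | intermediate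
10 | (E)-3-(2-hydroxy-3,4,6-trimethoxyphenyl)-1-(4-isopropoxy-2-methoxyphenyl)-2-methoxyprop-2-en-1-one (hydroxyaryl group cis to the aroyl group) | COc1cc(OC)c(OC)c(O)c1/C=C(/OC)C(=O)c1ccc(OC(C)C)cc1OC | intermediate
11 | 4'-isopropoxy-3,5,7,8,2'-pentamethoxyflavylium chloride (2-(4-isopropoxy-2-methoxyphenyl)-3,5,7,8-tetramethoxychromenylium chloride) | COc1cc(OC(C)C)ccc1-c1[o+]c2c(OC)c(OC)cc(OC)c2cc1OC.[Cl-] | intermediate
12 | 2-(4-isopropoxy-2-methoxyphenyl)-3,5,7,8-tetramethoxy-4H-chromene | COc1cc(OC(C)C)ccc1C1=C(OC)Cc2c(OC)cc(OC)c(OC)c2O1 | intermediate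
13 | 4-(tert-butylperoxy)-2-(4-isopropoxy-2-methoxyphenyl)-3,5,7,8-tetramethoxy-4H-chromene (racemic) | COc1cc(OC(C)C)ccc1C1=C(OC)C(OOC(C)(C)C)c2c(OC)cc(OC)c(OC)c2O1 | intermediate
14 | 4'-isopropoxy-3,5,7,8,2'-pentamethoxyflavone (2-(4-isopropoxy-2-methoxyphenyl)-3,5,7,8-tetramethoxy-4H-chromen-4-one) | COc1cc(OC(C)C)ccc1-c1oc2c(OC)c(OC)cc(OC)c2c(=O)c1OC | intermediate
15 | 5,4'-dihydroxy-3,7,8,2'-tetramethoxyflavone (5-hydroxy-2-(4-hydroxy-2-methoxyphenyl)-3,7,8-trimethoxy-4H-chromen-4-one) | COc1cc(O)ccc1-c1oc2c(OC)c(OC)cc(O)c2c(=O)c1OC | target

**Count and risks**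

Total: 8 steps. Longest linear sequence: 6 steps (steps 1, 2, 5, 6, 7, 8; the ring B branch through steps 3, 4, 5, 6, 7, 8 is equally long).

Steps most likely to fail:

1. Step 7. The 4H-chromene may lose a second electron and return to the flavylium cation, after which peroxide attack at C2 would cleave the heterocycle. The electron-rich C2=C3 enol ether may also be attacked directly. The fallback places the C4 oxygen before ring closure and forms the same two bonds in separate operations. It sets out from 4 and 9. Aldehyde 4 is protected with chloromethyl methyl ether and i-Pr2NEt in CH2Cl2 as 2-(methoxymethoxy)-3,4,6-trimethoxybenzaldehyde F1. The lithium enolate of 9 (LiN(i-Pr)2, THF, −78 °C) adds to F1 in an aldol addition to give 3-hydroxy-1-(4-isopropoxy-2-methoxyphenyl)-2-methoxy-3-[2-(methoxymethoxy)-3,4,6-trimethoxyphenyl]propan-1-one F2 as a mixture of diastereomers. Dess–Martin periodinane oxidises F2 to 1-(4-isopropoxy-2-methoxyphenyl)-2-methoxy-3-[2-(methoxymethoxy)-3,4,6-trimethoxyphenyl]propane-1,3-dione F3. Warm HCl in methanol removes the acetal and cyclodehydrates the freed o-hydroxyaryl 1,3-diketone, and the route is rejoined at 14.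

2. Step 6. Hydride may be delivered to C2 in competition with C4, and the enol ether may hydrolyse or air-oxidise during work-up. The fallback builds 12 with C4 already at the methylene level and uses no hydride on the cation. It sets out from 4 and 9. NaBH4 in methanol reduces 4 to 2-(hydroxymethyl)-3,5,6-trimethoxyphenol F4. Catalytic TsOH in toluene over molecular sieves turns F4 into the o-quinone methide, the enol of 9 adds to its methylene carbon (C3–C4), the phenol closes onto the ketone (O1–C2) and dehydration follows. This is the known acid-catalysed annulation of salicyl alcohols with enolisable carbonyl compounds to 4H-chromenes, and the route is rejoined at 12.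

3. Step 5. The aldol condensation between a hindered ketone and an electron-rich, doubly ortho-substituted aldehyde may be sluggish, so that the mixture stalls before ring closure or the salt does not separate. The fallback divides the event into a base-mediated carbon–carbon bond formation and a separate acid ring closure. It sets out from 4 and 9. Claisen–Schmidt condensation (KOH, EtOH, 50 °C) gives (Z)-3-(2-hydroxy-3,4,6-trimethoxyphenyl)-1-(4-isopropoxy-2-methoxyphenyl)-2-methoxyprop-2-en-1-one F5, the isomer with the hydroxyaryl group trans to the aroyl group, which is isolated. HCl in acetic acid with warming in daylight then isomerises the double bond and closes the ring, and the route is rejoined at 11.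

**Further compounds**

F1 | step 7 | 2-(methoxymethoxy)-3,4,6-trimethoxybenzaldehyde | COCOc1c(OC)c(OC)cc(OC)c1C=O
F2 | step 7 | 3-hydroxy-1-(4-isopropoxy-2-methoxyphenyl)-2-methoxy-3-[2-(methoxymethoxy)-3,4,6-trimethoxyphenyl]propan-1-one (mixture of diastereomers) | COCOc1c(OC)c(OC)cc(OC)c1C(O)C(OC)C(=O)c1ccc(OC(C)C)cc1OC
F3 | step 7 | 1-(4-isopropoxy-2-methoxyphenyl)-2-methoxy-3-[2-(methoxymethoxy)-3,4,6-trimethoxyphenyl]propane-1,3-dione (racemic) | COCOc1c(OC)c(OC)cc(OC)c1C(=O)C(OC)C(=O)c1ccc(OC(C)C)cc1OC
F4 | step 6 | 2-(hydroxymethyl)-3,5,6-trimethoxyphenol | COc1cc(OC)c(OC)c(O)c1CO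
F5 | step 5 | (Z)-3-(2-hydroxy-3,4,6-trimethoxyphenyl)-1-(4-isopropoxy-2-methoxyphenyl)-2-methoxyprop-2-en-1-one | COc1cc(OC)c(OC)c(O)c1/C=C(\OC)C(=O)c1ccc(OC(C)C)cc1OC
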